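**Retrosynthetic overview**

- The target comes from its 3'-O-benzyl ether by hydrogenolysis. That ether comes from the corresponding flavone (C2=C3 unsaturated) by catalytic asymmetric hydrogenation, which sets C2. Ring C is therefore built flat, one oxidation level above the target.
- The flavone comes from a one-flask [3+3] union that forms O1–C2 and C4–C4a. The partners are C,O-dilithiated 6-bromo-2,3-dimethoxyphenol (ring A) and the N-methoxy-N-methylamide of a 3-arylpropynoic acid (ring B with C2, C3 and C4).
- Enabling feature: in ring A, O1 on C8a and the ring carbon C4a are ortho neighbours, a 1,2-O,C-dinucleophile once C4a carries lithium in place of bromine. In ring C, C2 and C4 are 1,3-related, so at the alkynone level both are electrophilic (amide carbonyl and β-alkyne carbon).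
- Fragments: 2,3-dimethoxyphenol (ortho-bromination) and 3-hydroxy-4,5-dimethoxybenzaldehyde (benzylation, Corey–Fuchs homologation, trapping of the acetylide as the alkynyl Weinreb amide).
- Ring order: rings A and B are bought, ring C is closed in step 5, and the stereocentre follows in step 6.

Key step: step 5

Assumption: 2,3-dimethoxyphenol, 3-hydroxy-4,5-dimethoxybenzaldehyde and N-methoxy-N-methylcarbamoyl chloride are taken as purchased, and the sense of induction of the ruthenium–NHC hydrogenation is matched to 2S by the choice of the enantiomer of the carbene precursor.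

**Route**

Step 1
Reactants: 1 2,3-dimethoxyphenol
Product: 2 6-bromo-2,3-dimethoxyphenol
Conditions: NBS (1.0 equiv), i-Pr2NH (cat.), CH2Cl2, 0 °C
Reagents that add atoms: N-bromosuccinimide, O=C1CCC(=O)N1Br
Why: Amine-mediated ortho-selective electrophilic bromination of a 2-substituted phenol, in which the N-bromoamine formed in the flask is delivered through a hydrogen bond to the phenol oxygen, so that bromine should enter C6 (ortho to OH) and not C4.

Step 2
Reactants: 3 3-hydroxy-4,5-dimethoxybenzaldehyde
Product: 4 3-(benzyloxy)-4,5-dimethoxybenzaldehyde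
Conditions: BnBr, K2CO3, DMF, rt
Reagents that add atoms: benzyl bromide, BrCc1ccccc1
Why: Williamson ether synthesis on the only phenol masks the acidic ring B hydroxyl against the organolithium steps and the hydrogenation, with a group that leaves under neutral conditions at the end.

Step 3
Reactants: 4 3-(benzyloxy)-4,5-dimethoxybenzaldehyde
Product: 5 1-(benzyloxy)-5-(2,2-dibromoethenyl)-2,3-dimethoxybenzene
Conditions: CBr4, PPh3, Zn, CH2Cl2, 0 °C to rt
Reagents that add atoms: carbon tetrabromide, BrC(Br)(Br)Br
Why: First stage of the Corey–Fuchs reaction (Wittig-type dibromomethylenation by Ph3P=CBr2), which is reliable on electron-rich aryl aldehydes.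

Step 4
Reactants: 5 1-(benzyloxy)-5-(2,2-dibromoethenyl)-2,3-dimethoxybenzene
Product: 7 3-[3-(benzyloxy)-4,5-dimethoxyphenyl]-N-methoxy-N-methylprop-2-ynamide, via lithium acetylide 6 (not isolated)
Conditions: n-BuLi (2.1 equiv), THF, −78 °C to 0 °C; then ClC(O)N(OMe)Me, −78 °C to rt
Reagents that add atoms: N-methoxy-N-methylcarbamoyl chloride, CON(C)C(Cl)=O
Why: Second stage of the Corey–Fuchs reaction (bromine–lithium exchange, Fritsch–Buttenberg–Wiechell rearrangement, deprotonation) gives the lithium acetylide, whose acylation by the carbamoyl chloride should give the alkynyl Weinreb amide directly.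

Step 5
Reactants: 2 6-bromo-2,3-dimethoxyphenol; 7 3-[3-(benzyloxy)-4,5-dimethoxyphenyl]-N-methoxy-N-methylprop-2-ynamide
Product: 12 2-[3-(benzyloxy)-4,5-dimethoxyphenyl]-7,8-dimethoxy-4H-chromen-4-one, via dilithio phenoxide 8 (not isolated), via tetrahedral adduct 9 (not isolated), via hydroxyaryl ynone 10 (not isolated), via enaminone 11 (not isolated)
Conditions: 2, n-BuLi (2.1 equiv), Et2O–THF, −78 °C to 0 °C; then 7, −78 °C to 0 °C; then AcOH (2 equiv), Et2NH (excess), EtOH, 50 °C
Reagents that add atoms: none
Why: Deprotonation of the hydroxyl and bromine–lithium exchange turn 2 into the C,O-dilithio species 8, whose aryl carbanion (the future C4a) adds 1,2 to the amide carbonyl of 7 to give the chelate-stabilised tetrahedral adduct 9 and so forms the C4–C4a bond; the protic quench releases ynone 10, diethylamine adds to its β-alkyne carbon to give enaminone 11, and the ortho hydroxyl attacks that same carbon and expels the amine, which forms the O1–C2 bond. The closest known reaction types are the acylation of ortho-lithiated phenoxides by Weinreb amides to ortho-hydroxyaryl ketones and the secondary-amine-mediated cyclisation of ortho-hydroxyaryl ynones to flavones, run here in one flask. Ring C closes by a 6-endo-trig addition–elimination on the enaminone, formally a 6-endo-dig closure of the ynone. No stereocentre is formed, since C2 leaves this step trigonal and is set in step 6. The step needs three selectivities: the site of C-acylation on ring A, which the bromine at C6 of the phenol fixes; 1,2- over conjugate addition to the ynamide, which the hard aryllithium and the N-methoxy-N-methylamide favour; and six- over five-membered ring closure (flavone against aurone), which the amine relay secures because the α-carbon of the enaminone is no longer electrophilic. The benzyl and methyl ethers are inert to all three stages.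

Step 6
Reactants: 12 2-[3-(benzyloxy)-4,5-dimethoxyphenyl]-7,8-dimethoxy-4H-chromen-4-one
Product: 14 (2S)-2-[3-(benzyloxy)-4,5-dimethoxyphenyl]-7,8-dimethoxy-2,3-dihydro-4H-chromen-4-one, via cis-flavan-4-ol 13 (not isolated)
Conditions: [Ru(cod)(2-methylallyl)2] (cat.), 1,3-bis[1-(1-naphthyl)ethyl]imidazolinium tetrafluoroborate (SINpEt·HBF4, single enantiomer, cat.), KOt-Bu (cat.), H2 (100 bar), toluene, rt; then Dess–Martin periodinane, CH2Cl2, rt
Reagents that add atoms: none
Why: Ruthenium–NHC-catalysed asymmetric hydrogenation of the C2=C3 bond of a flavone, a known reaction type, in which the chiral carbene ligands on ruthenium select the face of C2 that receives hydrogen (catalyst control) and so should set 2S, while the part of the material reduced further at C4 to the cis alcohol 13 keeps its C2 configuration and is returned to the ketone by Dess–Martin oxidation.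

Step 7
Reactants: 14 (2S)-2-[3-(benzyloxy)-4,5-dimethoxyphenyl]-7,8-dimethoxy-2,3-dihydro-4H-chromen-4-one
Product: 15 (2S)-2-(3-hydroxy-4,5-dimethoxyphenyl)-7,8-dimethoxy-2,3-dihydro-4H-chromen-4-one
Conditions: H2 (1 atm), 10% Pd/C, EtOAc, rt
Reagents that add atoms: none
Why: Hydrogenolysis of the benzyl aryl ether under neutral conditions should free the ring B phenol without the base that would open ring C by retro-oxa-Michael reaction and scramble C2.

**Compound list**

1 | 2,3-dimethoxyphenol | COc1cccc(O)c1OC | starting material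
2 | 6-bromo-2,3-dimethoxyphenol | COc1ccc(Br)c(O)c1OC | intermediate
3 | 3-hydroxy-4,5-dimethoxybenzaldehyde | COc1cc(C=O)cc(O)c1OC | starting material
4 | 3-(benzyloxy)-4,5-dimethoxybenzaldehyde | COc1cc(C=O)cc(OCc2ccccc2)c1OC | intermediate
5 | 1-(benzyloxy)-5-(2,2-dibromoethenyl)-2,3-dimethoxybenzene | COc1cc(C=C(Br)Br)cc(OCc2ccccc2)c1OC | intermediate
6 | lithium [3-(benzyloxy)-4,5-dimethoxyphenyl]acetylide (formed in the flask) | COc1cc(C#C[Li])cc(OCc2ccccc2)c1OC | intermediate
7 | 3-[3-(benzyloxy)-4,5-dimethoxyphenyl]-N-methoxy-N-methylprop-2-ynamide | COc1cc(C#CC(=O)N(C)OC)cc(OCc2ccccc2)c1OC | intermediate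
8 | lithium 6-lithio-2,3-dimethoxyphenoxide (formed in the flask) | COc1ccc([Li])c(O[Li])c1OC | intermediate
9 | dilithium salt of the tetrahedral adduct of 8 to the amide carbonyl of 7, racemic at the new carbinol carbon (formed in the flask) | COc1ccc(C(O[Li])(C#Cc2cc(OC)c(OC)c(OCc3ccccc3)c2)N(C)OC)c(O[Li])c1OC | intermediate
10 | 3-[3-(benzyloxy)-4,5-dimethoxyphenyl]-1-(2-hydroxy-3,4-dimethoxyphenyl)prop-2-yn-1-one (formed in the flask) | COc1ccc(C(=O)C#Cc2cc(OC)c(OC)c(OCc3ccccc3)c2)c(O)c1OC | intermediate
11 | (2E)-3-[3-(benzyloxy)-4,5-dimethoxyphenyl]-3-(diethylamino)-1-(2-hydroxy-3,4-dimethoxyphenyl)prop-2-en-1-one (formed in the flask; drawn as E, the geometry has no consequence) | COc1ccc(C(=O)/C=C(/N(CC)CC)c2cc(OC)c(OC)c(OCc3ccccc3)c2)c(O)c1OC | intermediate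
12 | 2-[3-(benzyloxy)-4,5-dimethoxyphenyl]-7,8-dimethoxy-4H-chromen-4-one | COc1cc(-c2cc(=O)c3ccc(OC)c(OC)c3o2)cc(OCc2ccccc2)c1OC | intermediate
13 | (2S,4S)-2-[3-(benzyloxy)-4,5-dimethoxyphenyl]-7,8-dimethoxy-3,4-dihydro-2H-chromen-4-ol, 2,4-cis (formed in the flask) | COc1cc([C@@H]2C[C@H](O)c3ccc(OC)c(OC)c3O2)cc(OCc2ccccc2)c1OC | intermediate
14 | (2S)-2-[3-(benzyloxy)-4,5-dimethoxyphenyl]-7,8-dimethoxy-2,3-dihydro-4H-chromen-4-one | COc1cc([C@@H]2CC(=O)c3ccc(OC)c(OC)c3O2)cc(OCc2ccccc2)c1OC | intermediate
15 | (2S)-2-(3-hydroxy-4,5-dimethoxyphenyl)-7,8-dimethoxy-2,3-dihydro-4H-chromen-4-one | COc1cc([C@@H]2CC(=O)c3ccc(OC)c(OC)c3O2)cc(O)c1OC | target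

**Summary**

Total step count: 7. Longest linear sequence: 6 steps (steps 2, 3, 4, 5, 6 and 7, from 3 to 15).

Steps most likely to fail:

1. Step 5. The aryllithium may add to the alkyne in conjugate fashion instead of to the amide carbonyl, or the ortho hydroxyl may close on the α-carbon before the amine relay is in place, which would give the five-membered aurone. The fallback forms the same bonds one at a time with known chemistry; it sets out from 2 and 4 and returns at 12. The dilithio species 8, made as in step 5, is acetylated with N-methoxy-N-methylacetamide to give 1-(2-hydroxy-3,4-dimethoxyphenyl)ethanone F1. Claisen–Schmidt condensation of this ketone with aldehyde 4 (KOH, EtOH, rt) gives (2E)-3-[3-(benzyloxy)-4,5-dimethoxyphenyl]-1-(2-hydroxy-3,4-dimethoxyphenyl)prop-2-en-1-one F2. Oxidative cyclisation of the chalcone (I2 cat., DMSO, 120 °C) gives flavone 12.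

2. Step 6. Facial selectivity at C2 may be insufficient on this ortho-oxygenated, electron-rich flavone, and the basic catalyst may cause partial ring opening and reclosure of the product. The fallback replaces enantioselective hydrogenation by a kinetic resolution; it sets out from 12 and returns at 14. Conjugate reduction (LiBH(s-Bu)3, THF, −78 °C) gives rac-2-[3-(benzyloxy)-4,5-dimethoxyphenyl]-7,8-dimethoxy-2,3-dihydro-4H-chromen-4-one F3. Asymmetric transfer hydrogenation (RhCl(C5Me5)[TsDPEN] of the configuration that consumes the 2R ketone, HCO2H/Et3N, EtOAc, rt) should reduce only the 2R enantiomer, to (2R,4R)-2-[3-(benzyloxy)-4,5-dimethoxyphenyl]-7,8-dimethoxy-3,4-dihydro-2H-chromen-4-ol F4. The unreacted 2S ketone 14 is separated by chromatography, at the cost of at most half of the material.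

3. Step 1. Bromination may occur at C4 (para to the hydroxyl) or twice. The fallback replaces electrophilic substitution by directed ortho-metalation; it sets out from 1 and returns at 2. Protection (MOMCl, i-Pr2NEt, CH2Cl2) gives 1,2-dimethoxy-3-(methoxymethoxy)benzene F5. Lithiation ortho to the stronger directing methoxymethoxy group (n-BuLi, THF, 0 °C) and quench with BrCCl2CCl2Br give 1-bromo-3,4-dimethoxy-2-(methoxymethoxy)benzene F6. Acetal cleavage (HCl, MeOH, rt) gives 2.

Further compounds
F1 | step 5 | 1-(2-hydroxy-3,4-dimethoxyphenyl)ethanone | CC(=O)c1ccc(OC)c(OC)c1O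
F2 | step 5 | (2E)-3-[3-(benzyloxy)-4,5-dimethoxyphenyl]-1-(2-hydroxy-3,4-dimethoxyphenyl)prop-2-en-1-one | COc1ccc(C(=O)/C=C/c2cc(OC)c(OC)c(OCc3ccccc3)c2)c(O)c1OC
F3 | step 6 | rac-2-[3-(benzyloxy)-4,5-dimethoxyphenyl]-7,8-dimethoxy-2,3-dihydro-4H-chromen-4-one | COc1cc(C2CC(=O)c3ccc(OC)c(OC)c3O2)cc(OCc2ccccc2)c1OC
F4 | step 6 | (2R,4R)-2-[3-(benzyloxy)-4,5-dimethoxyphenyl]-7,8-dimethoxy-3,4-dihydro-2H-chromen-4-ol | COc1cc([C@H]2C[C@@H](O)c3ccc(OC)c(OC)c3O2)cc(OCc2ccccc2)c1OC
F5 | step 1 | 1,2-dimethoxy-3-(methoxymethoxy)benzene | COCOc1cccc(OC)c1OC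
F6 | step 1 | 1-bromo-3,4-dimethoxy-2-(methoxymethoxy)benzene | COCOc1c(Br)ccc(OC)c1OC
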